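Four neighbouring flasks hold one charge and differ in how it goes in.

| flask | starting material | second substrate | protic impurity | enzyme | time | remark |
|---|---|---|---|---|---|---|
| north | 32 mM (fed, over 3.0 s) | 1.10 equiv | 3.20 mM | 0.02 mol% | 15 s | all else is in the flask from the start; the feed brings no volume worth counting |
| south-west | 32 mM | 1.10 equiv | 3.20 mM | 0.02 mol% | 15 s | everything together at the start |
| south | 32 mM | 1.10 equiv (fed, over 12 s) | 3.20 mM | 0.02 mol% | 15 s | all else is in the flask from the start; the feed brings no volume worth counting |
| north-east | 32 mM (fed, over 12 s) | 1.10 equiv | 3.20 mM | 0.02 mol% | 15 s | all else is in the flask from the start; the feed brings no volume worth counting |

    starting material + enzyme ⇌ starting complex (K1 = 37 /M, k1 = 59000 /M/s)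
    second substrate + starting complex ⇌ ternary complex (K2 = 32 /M, k2 = 1.6 × 10⁵ /M/s)
    ternary complex → enzyme + target (k3 = 700 /s)
    second substrate + protic impurity → quenched reagent (k4 = 2.9 /M/s)

1. the flask that comes out highest in amount of target, in percent of the starting material charged, or "all alike" when all lie within 1.5 percentage points (north / south-west / south / north-east / all alike)
2. target at the end, in percent of the starting material charged, north
3. target at the end, in percent of the starting material charged, south-west
4. target at the end, in percent of the starting material charged, south
5. target at the end, in percent of the starting material charged, north-east

The third step runs one way. The second substrate less the protic impurity comes to 32.0 mM, which matches the starting material. So the end state to approach is target equal to the charge, and the question is how fast. The enzyme stands at 6.40 µM.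

Setting making equal to using for both complexes gives φ, the share of enzyme held as ternary complex. Its inverse is one, plus 1.38 from the terms inverse in one substrate, plus 0.855 from the term inverse in their product. At the charge, φ is therefore 0.309. The charge divided by the starting rate, which is the third-step constant times enzyme times φ, comes to 23.1 s. This is the clearing time τ.

A bench rule reads the run as first order with this time, so the target share is one minus exp(−t/τ). A steady feed is then counted as a delay of half its length, the mean arrival time of what is fed. The rule gives 47.7% for south-west, 44.2% for north, 32.2% for south and 32.2% for north-east, and its winner is south-west.

The rule needs a rate proportional to what remains. With both substrates falling together to a fraction f of their charge, the product term grows as the inverse square of f. It overtakes the rest of the sum at f = 0.463. For south-west the rule reaches that point at 17.8 s, later than the 15 s asked, so the asked end of south-west lies inside the border.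

The forecast named south-west, with 45% for north, 46.4% for south-west, 34% for south and 35.2% for north-east, on the ground that “anything that keeps either substrate low early costs product”. It parts the two slow feeds, which this reckoning leaves equal.

The simulation puts south-west highest, with 44.0% in north, 46.4% in south-west, 33.8% in south and 35.3% in north-east. Left until 150 s, south-west reaches 94.8%. The steady-state φ holds no enzyme term, so τ scales inversely with loading. At 0.023 mol% of enzyme, τ shortens to 19.8 s, and the rule adds 5.32% of the charge to south-west. The simulated south-west at that loading moved by 5 points.

(The rate constants are invented.)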